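**Retrosynthetic overview**
1. The C8 tiglate goes on last. The ten-membered carbocycle is closed at C7–C8: a C8 α-hydroxyalkyl radical (made by hydrogen-atom abstraction from a primary alcohol) displaces the sulfonyl group of a 4-sulfonylbutenolide, which also sets C8.
2. The butenolide (C6–C7 bond, lactone, C13 acetate) comes in one operation from an epoxy aldehyde and a metalated β-sulfonyl acrylate; Felkin–Anh addition sets C6.
3. The two epoxides are placed on an acyclic (2Z,6Z)-diene by reagent control: Sharpless epoxidation (C4/C5), then Shi epoxidation (C1/C10).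
4. The diene comes from γ-alkylation of the senecioic acid dienolate with a Z-allylic iodide, itself made by ring-opening 4-methyl-3,6-dihydro-2H-pyran.
5. Ring order: 4,5-epoxide, 1,10-epoxide, butenolide, ten-membered ring.

Assumption: compounds 1, 3, 10 and 19 and the L-fructose-derived Shi ketone are bought; intermediate 11 is racemic; locants C1–C15 in the text are the germacrane locants of the target.

**Step 1**
Reactants: 1 4-methyl-3,6-dihydro-2H-pyran
Product: 2 tert-butyl{[(3Z)-5-iodo-3-methylpent-3-en-1-yl]oxy}dimethylsilane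
Conditions: TBSCl, NaI, MeCN, 0 °C to rt, dark; used crude
Reagents that add atoms: tert-butyldimethylsilyl chloride CC(C)(C)[Si](C)(C)Cl; sodium iodide [Na+].[I-]
Why: In situ tert-butyldimethylsilyl iodide silylates the ring oxygen and iodide opens the oxonium by SN2 attack at the allylic CH2 (silyl iodide ether cleavage), so the Z-trisubstituted alkene is taken over unchanged from the ring and the C8 oxygen leaves the step already protected.

**Step 2**
Reactants: 2 tert-butyl{[(3Z)-5-iodo-3-methylpent-3-en-1-yl]oxy}dimethylsilane; 3 3-methylbut-2-enoic acid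
Product: 5 (2Z,6Z)-9-[(tert-butyldimethylsilyl)oxy]-3,7-dimethylnona-2,6-dienoic acid, via dilithium dienolate 4 (not isolated)
Conditions: 3, LiN(iPr)2 (2 equiv), THF, −78 to 0 °C; CuI, −78 °C; then 2, −78 to −20 °C; H3O+ work-up
Reagents that add atoms: none
Why: γ-Selective allylic alkylation of the copper dienolate of the senecioic acid dianion (Katzenellenbogen alkylation): the dianion forms by loss of the methyl proton syn to the carboxylate, so the new chain ends up cis to CO2H (2Z; minor 2E and α-alkylated isomers are removed by chromatography), and SN2 attack at the primary allylic iodide keeps the 6Z alkene.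

**Step 3**
Reactants: 5 (2Z,6Z)-9-[(tert-butyldimethylsilyl)oxy]-3,7-dimethylnona-2,6-dienoic acid
Product: 6 (2Z,6Z)-9-[(tert-butyldimethylsilyl)oxy]-3,7-dimethylnona-2,6-dien-1-ol
Conditions: LiAlH4, Et2O, 0 °C
Reagents that add atoms: none
Why: LiAlH4 reduces the conjugated acid to the allylic alcohol by 1,2-hydride delivery (carboxylic acid reduction) without touching the silyl ether or either alkene geometry.

**Step 4**
Reactants: 6 (2Z,6Z)-9-[(tert-butyldimethylsilyl)oxy]-3,7-dimethylnona-2,6-dien-1-ol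
Product: 7 [(2R,3S)-3-{(3Z)-6-[(tert-butyldimethylsilyl)oxy]-4-methylhex-3-en-1-yl}-3-methyloxiran-2-yl]methanol
Conditions: Ti(OiPr)4 (10 mol%), D-(−)-diisopropyl tartrate (12 mol%), t-BuOOH, 4 Å MS, CH2Cl2, −20 °C
Reagents that add atoms: tert-butyl hydroperoxide CC(C)(C)OO
Why: Sharpless asymmetric epoxidation is specific for the allylic alkene and, with the D-(−)-tartrate, delivers oxygen to the face that gives the (2R,3S)-epoxy alcohol (C5 R, C4 S of the target; the mirror image of the known L-(+)-tartrate/nerol result).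

**Step 5**
Reactants: 7 [(2R,3S)-3-{(3Z)-6-[(tert-butyldimethylsilyl)oxy]-4-methylhex-3-en-1-yl}-3-methyloxiran-2-yl]methanol
Product: 8 [(2R,3S)-3-(2-{(2S,3R)-3-[2-[(tert-butyldimethylsilyl)oxy]ethyl]-3-methyloxiran-2-yl}ethyl)-3-methyloxiran-2-yl]methanol
Conditions: L-fructose-derived Shi ketone (30 mol%), KHSO5 (Oxone), K2CO3, Bu4NHSO4, MeCN–CH2(OMe)2–aq. Na2B4O7 buffer, 0 °C
Reagents that add atoms: potassium peroxymonosulfate (Oxone) [K+].[O-]S(=O)(=O)OO
Why: Shi asymmetric epoxidation (chiral dioxirane, spiro transition state) of the one remaining trisubstituted Z-alkene; the L-fructose-derived ketone places oxygen on the face that gives the (2S,3R)-epoxide (C1 S, C10 R) by reagent control, independent of the remote epoxide.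

**Step 6**
Reactants: 8 [(2R,3S)-3-(2-{(2S,3R)-3-[2-[(tert-butyldimethylsilyl)oxy]ethyl]-3-methyloxiran-2-yl}ethyl)-3-methyloxiran-2-yl]methanol
Product: 9 (2S,3S)-3-(2-{(2S,3R)-3-[2-[(tert-butyldimethylsilyl)oxy]ethyl]-3-methyloxiran-2-yl}ethyl)-3-methyloxirane-2-carbaldehyde
Conditions: Dess–Martin periodinane, pyridine, CH2Cl2, 0 °C
Reagents that add atoms: none
Why: Dess–Martin oxidation of the primary alcohol under pyridine buffering gives the cis-epoxy aldehyde without epimerization because the oxirane C–H is not enolizable (the descriptor at C5 changes from R to S only because CHO now outranks C4).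

**Step 7**
Reactants: 10 methyl 2-(hydroxymethyl)prop-2-enoate
Product: 12 methyl (2E)-2-(hydroxymethyl)-3-(phenylsulfonyl)prop-2-enoate, via iodo sulfone 11 (not isolated)
Conditions: PhSO2Na, I2, MeCN, rt, dark; then Et3N (1 equiv), 0 °C
Reagents that add atoms: sodium benzenesulfinate [Na+].[O-]S(=O)c1ccccc1
Why: Radical iodosulfonylation of the acrylate (PhSO2• adds to the CH2 terminus, iodine-atom transfer to the tertiary α-ester radical) followed by E1cB loss of HI through the acidic α-sulfonyl C–H gives the vinyl sulfone as the E isomer, with the sulfonyl group trans to the ester.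

**Step 8**
Reactants: 9 (2S,3S)-3-(2-{(2S,3R)-3-[2-[(tert-butyldimethylsilyl)oxy]ethyl]-3-methyloxiran-2-yl}ethyl)-3-methyloxirane-2-carbaldehyde; 12 methyl (2E)-2-(hydroxymethyl)-3-(phenylsulfonyl)prop-2-enoate
Product: 16 {(5S)-5-[(2R,3S)-3-(2-{(2S,3R)-3-[2-[(tert-butyldimethylsilyl)oxy]ethyl]-3-methyloxiran-2-yl}ethyl)-3-methyloxiran-2-yl]-2-oxo-4-(phenylsulfonyl)-2,5-dihydrofuran-3-yl}methyl acetate, via dimagnesiated sulfone 13 (not isolated), via open-chain alkoxide adduct 14 (not isolated), via butenolide alkoxide 15 (not isolated)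
Conditions: 12, TMPMgCl·LiCl (2.2 equiv), THF, −78 °C; 9, −78 to −20 °C; then Ac2O, 0 °C
Reagents that add atoms: acetic anhydride CC(=O)OC(C)=O
Why: Proposed new method: the amide base first forms the magnesium alkoxide (which blocks γ-deprotonation) and then removes the vinylic C–H that is α to the sulfonyl group and cis to the ester, the chelated β-magnesio acrylate adds to the aldehyde under Felkin–Anh (Cornforth) control anti to the epoxide C–O to set C6, the cis alkoxide lactonizes and Ac2O caps the primary alkoxide; the closest known reactions are the Schmidt tetronate synthesis from β-lithiated β-alkoxy- and β-thioacrylates with aldehydes and TMPMgCl·LiCl metalations of functionalized acrylates.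

**Step 9**
Reactants: 16 {(5S)-5-[(2R,3S)-3-(2-{(2S,3R)-3-[2-[(tert-butyldimethylsilyl)oxy]ethyl]-3-methyloxiran-2-yl}ethyl)-3-methyloxiran-2-yl]-2-oxo-4-(phenylsulfonyl)-2,5-dihydrofuran-3-yl}methyl acetate
Product: 17 {(5S)-5-[(2R,3S)-3-(2-{(2S,3R)-3-(2-hydroxyethyl)-3-methyloxiran-2-yl}ethyl)-3-methyloxiran-2-yl]-2-oxo-4-(phenylsulfonyl)-2,5-dihydrofuran-3-yl}methyl acetate
Conditions: HF·pyridine, pyridine, THF, 0 °C to rt
Reagents that add atoms: none
Why: Fluoride-driven Si–O cleavage (desilylation) with pyridine-buffered HF leaves the two trisubstituted epoxides, the acetate and the vinyl sulfone intact and frees the primary C8 alcohol.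

**Step 10** (key step)
Reactants: 17 {(5S)-5-[(2R,3S)-3-(2-{(2S,3R)-3-(2-hydroxyethyl)-3-methyloxiran-2-yl}ethyl)-3-methyloxiran-2-yl]-2-oxo-4-(phenylsulfonyl)-2,5-dihydrofuran-3-yl}methyl acetate
Product: 18 (1S,4S,5R,6R,8R,10R)-13-acetoxy-1,10:4,5-diepoxy-8-hydroxygermacr-7(11)-en-12,6-olide
Conditions: (Bu4N)4[W10O32] (5 mol%), MeCN (1 mM), 390 nm LEDs, Ar, 25 °C; aq. NaHCO3 work-up
Reagents that add atoms: none
Why: Proposed new method: excited decatungstate abstracts the hydridic α-hydroxy C8–H, the nucleophilic α-hydroxyalkyl radical attacks C7 of the β-sulfonyl butenolide and β-scission of PhSO2• (returned as PhSO2H by back hydrogen transfer) restores the C7=C11 alkene and closes the ten-membered ring, C8 being set R because the radical adds anti to the C5 substituent on C6 (trans-fused transition state, as in additions to γ-substituted butenolides) with its C–H over C11/CH2OAc (allylic 1,3-strain) and the OH turned outward; the closest known reactions are decatungstate- or benzophenone-mediated C–H alkenylations with vinyl sulfones and ipso-substitution radical cyclizations onto vinyl and heteroaryl sulfones.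

**Step 11**
Reactants: 18 (1S,4S,5R,6R,8R,10R)-13-acetoxy-1,10:4,5-diepoxy-8-hydroxygermacr-7(11)-en-12,6-olide; 19 (2E)-2-methylbut-2-enoyl chloride (tigloyl chloride)
Product: 20 (1S,4S,5R,6R,8R,10R)-13-acetoxy-1,10:4,5-diepoxy-8-[(2E)-2-methylbut-2-enoyloxy]germacr-7(11)-en-12,6-olide (CNP0251711.3)
Conditions: 19, pyridine, DMAP (cat.), CH2Cl2, 0 °C to rt
Reagents that add atoms: none
Why: DMAP-catalysed O-acylation of the secondary allylic alcohol with the E acid chloride proceeds with retention at C8 and without E/Z isomerization, giving the tiglate and completing the target.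

**Compound list**
1 | 4-methyl-3,6-dihydro-2H-pyran | CC1=CCOCC1 | starting material
2 | tert-butyl{[(3Z)-5-iodo-3-methylpent-3-en-1-yl]oxy}dimethylsilane | CC(C)(C)[Si](C)(C)OCC/C(C)=C\CI | intermediate
3 | 3-methylbut-2-enoic acid | CC(C)=CC(=O)O | starting material
4 | dilithium dienolate of 3-methylbut-2-enoic acid | [Li+].[Li+].C=C(C)C=C([O-])[O-] | intermediate
5 | (2Z,6Z)-9-[(tert-butyldimethylsilyl)oxy]-3,7-dimethylnona-2,6-dienoic acid | CC(C)(C)[Si](C)(C)OCC/C(C)=C\CC/C(C)=C\C(=O)O | intermediate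
6 | (2Z,6Z)-9-[(tert-butyldimethylsilyl)oxy]-3,7-dimethylnona-2,6-dien-1-ol | CC(C)(C)[Si](C)(C)OCC/C(C)=C\CC/C(C)=C\CO | intermediate
7 | [(2R,3S)-3-{(3Z)-6-[(tert-butyldimethylsilyl)oxy]-4-methylhex-3-en-1-yl}-3-methyloxiran-2-yl]methanol | CC(C)(C)[Si](C)(C)OCC/C(C)=C\CC[C@]1(C)O[C@@H]1CO | intermediate
8 | [(2R,3S)-3-(2-{(2S,3R)-3-[2-[(tert-butyldimethylsilyl)oxy]ethyl]-3-methyloxiran-2-yl}ethyl)-3-methyloxiran-2-yl]methanol | CC(C)(C)[Si](C)(C)OCC[C@@]1(C)O[C@H]1CC[C@]2(C)O[C@@H]2CO | intermediate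
9 | (2S,3S)-3-(2-{(2S,3R)-3-[2-[(tert-butyldimethylsilyl)oxy]ethyl]-3-methyloxiran-2-yl}ethyl)-3-methyloxirane-2-carbaldehyde | CC(C)(C)[Si](C)(C)OCC[C@@]1(C)O[C@H]1CC[C@]2(C)O[C@@H]2C=O | intermediate
10 | methyl 2-(hydroxymethyl)prop-2-enoate | C=C(CO)C(=O)OC | starting material
11 | methyl 2-(hydroxymethyl)-2-iodo-3-(phenylsulfonyl)propanoate (racemic) | COC(=O)C(I)(CO)CS(=O)(=O)c1ccccc1 | intermediate
12 | methyl (2E)-2-(hydroxymethyl)-3-(phenylsulfonyl)prop-2-enoate | COC(=O)/C(CO)=C/S(=O)(=O)c1ccccc1 | intermediate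
13 | O,C3-bis(chloromagnesio) derivative of 12 | COC(=O)/C(CO[Mg]Cl)=C(\[Mg]Cl)/S(=O)(=O)c1ccccc1 | intermediate
14 | open-chain bis(chloromagnesium alkoxide) adduct of 13 and 9 (C6–C7 bond formed, C6 cis to the ester) | CC(C)(C)[Si](C)(C)OCC[C@@]1(C)O[C@H]1CC[C@]2(C)O[C@@H]2[C@H](O[Mg]Cl)/C(S(=O)(=O)c3ccccc3)=C(CO[Mg]Cl)\C(=O)OC | intermediate
15 | chloromagnesium alkoxide of the 3-(hydroxymethyl)-4-(phenylsulfonyl)butenolide | CC(C)(C)[Si](C)(C)OCC[C@@]1(C)O[C@H]1CC[C@]2(C)O[C@@H]2[C@@H]3OC(=O)C(CO[Mg]Cl)=C3S(=O)(=O)c4ccccc4 | intermediate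
16 | {(5S)-5-[(2R,3S)-3-(2-{(2S,3R)-3-[2-[(tert-butyldimethylsilyl)oxy]ethyl]-3-methyloxiran-2-yl}ethyl)-3-methyloxiran-2-yl]-2-oxo-4-(phenylsulfonyl)-2,5-dihydrofuran-3-yl}methyl acetate | CC(C)(C)[Si](C)(C)OCC[C@@]1(C)O[C@H]1CC[C@]2(C)O[C@@H]2[C@@H]3OC(=O)C(COC(C)=O)=C3S(=O)(=O)c4ccccc4 | intermediate
17 | {(5S)-5-[(2R,3S)-3-(2-{(2S,3R)-3-(2-hydroxyethyl)-3-methyloxiran-2-yl}ethyl)-3-methyloxiran-2-yl]-2-oxo-4-(phenylsulfonyl)-2,5-dihydrofuran-3-yl}methyl acetate | OCC[C@@]1(C)O[C@H]1CC[C@]2(C)O[C@@H]2[C@@H]3OC(=O)C(COC(C)=O)=C3S(=O)(=O)c4ccccc4 | intermediate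
18 | (1S,4S,5R,6R,8R,10R)-13-acetoxy-1,10:4,5-diepoxy-8-hydroxygermacr-7(11)-en-12,6-olide | O[C@@H]1C[C@@]2(C)O[C@H]2CC[C@]2(C)O[C@@H]2[C@@H]2OC(=O)C(COC(C)=O)=C21 | intermediate
19 | (2E)-2-methylbut-2-enoyl chloride (tigloyl chloride) | C/C=C(\C)C(Cl)=O | starting material
20 | (1S,4S,5R,6R,8R,10R)-13-acetoxy-1,10:4,5-diepoxy-8-[(2E)-2-methylbut-2-enoyloxy]germacr-7(11)-en-12,6-olide | C/C=C(\C)C(=O)O[C@@H]1C[C@@]2(C)O[C@H]2CC[C@]2(C)O[C@@H]2[C@@H]2OC(=O)C(COC(C)=O)=C21 | target

**Totals**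
Total step count: 11. Longest linear sequence: 10 steps (steps 1–6 and 8–11; step 7 is the side branch).

**Three steps most likely to fail**

Step 10 (radical macrocyclization). The radical must attack a fully substituted sp2 carbon while closing a ten-membered ring, and the C8 configuration rests on a transition-state model rather than on precedent. Fallback, setting out from 17 and coming back at 18: the primary alcohol is oxidized with pyridine-buffered Dess–Martin periodinane at 0 °C to the β,γ-epoxy aldehyde F1, which is used at once. Under the same decatungstate irradiation the formyl hydrogen is abstracted, and the acyl radical, a smaller and faster σ-radical, closes the ring by the same sulfonyl displacement to give the macrocyclic C8 ketone F2. Reduction of this enone-type ketone with the (S)-Me-CBS oxazaborolidine and catecholborane then sets C8 (R) by reagent control instead of by the ring, giving 18.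

Step 8 (one-pot butenolide assembly). The double metalation of 12 may be unselective, the liberated methoxide may displace the sulfonyl group, and the Felkin ratio may be modest. Fallback, setting out from 9 and coming back at 16: lithiated methyl propiolate (LiN(SiMe3)2, THF, −78 °C) adds to the aldehyde with the same Felkin sense to give the γ-hydroxy ynoate F3. LiSPh with monomeric formaldehyde in THF (thia-Michael addition, trapping of the allenolate at C11, lactonization of the C6 alkoxide after thiolate-mediated E/Z equilibration) gives the 3-(hydroxymethyl)-4-(phenylthio)butenolide F4. Ac2O/pyridine gives the acetate F5, and mCPBA (2.2 equiv, CH2Cl2, 0 °C) oxidizes the sulfide to the sulfone 16.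

Step 2 (dienolate γ-alkylation). The γ/α and 2Z/2E ratios are only moderate in the precedent and could be worse here. Fallback, setting out from 2 and coming back at 6: the dianion of but-2-ynoic acid (LiN(iPr)2, THF–HMPA) is alkylated at C4 by iodide 2 to give the enynoic acid F6. Trimethylsilyldiazomethane gives the methyl ester F7. Me2CuLi at −78 °C adds methyl and hydrogen syn across the ynoate, which places the chain cis to the ester and gives the (2Z,6Z)-dienoate F8. i-Bu2AlH at −78 °C reduces the ester to the allylic alcohol 6.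

**Further compounds**
F1 | step 10 | {(5S)-5-[(2R,3S)-3-methyl-3-(2-{(2S,3R)-3-methyl-3-(2-oxoethyl)oxiran-2-yl}ethyl)oxiran-2-yl]-2-oxo-4-(phenylsulfonyl)-2,5-dihydrofuran-3-yl}methyl acetate | O=CC[C@@]1(C)O[C@H]1CC[C@]2(C)O[C@@H]2[C@@H]3OC(=O)C(COC(C)=O)=C3S(=O)(=O)c4ccccc4
F2 | step 10 | (1S,4S,5R,6R,10R)-13-acetoxy-1,10:4,5-diepoxy-8-oxogermacr-7(11)-en-12,6-olide | O=C1C[C@@]2(C)O[C@H]2CC[C@]2(C)O[C@@H]2[C@@H]2OC(=O)C(COC(C)=O)=C12
F3 | step 8 | methyl (4R)-4-[(2R,3S)-3-(2-{(2S,3R)-3-[2-[(tert-butyldimethylsilyl)oxy]ethyl]-3-methyloxiran-2-yl}ethyl)-3-methyloxiran-2-yl]-4-hydroxybut-2-ynoate | CC(C)(C)[Si](C)(C)OCC[C@@]1(C)O[C@H]1CC[C@]2(C)O[C@@H]2[C@H](O)C#CC(=O)OC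
F4 | step 8 | (5S)-5-[(2R,3S)-3-(2-{(2S,3R)-3-[2-[(tert-butyldimethylsilyl)oxy]ethyl]-3-methyloxiran-2-yl}ethyl)-3-methyloxiran-2-yl]-3-(hydroxymethyl)-4-(phenylsulfanyl)furan-2(5H)-one | CC(C)(C)[Si](C)(C)OCC[C@@]1(C)O[C@H]1CC[C@]2(C)O[C@@H]2[C@@H]3OC(=O)C(CO)=C3Sc4ccccc4
F5 | step 8 | {(5S)-5-[(2R,3S)-3-(2-{(2S,3R)-3-[2-[(tert-butyldimethylsilyl)oxy]ethyl]-3-methyloxiran-2-yl}ethyl)-3-methyloxiran-2-yl]-2-oxo-4-(phenylsulfanyl)-2,5-dihydrofuran-3-yl}methyl acetate | CC(C)(C)[Si](C)(C)OCC[C@@]1(C)O[C@H]1CC[C@]2(C)O[C@@H]2[C@@H]3OC(=O)C(COC(C)=O)=C3Sc4ccccc4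
F6 | step 2 | (6Z)-9-[(tert-butyldimethylsilyl)oxy]-7-methylnon-6-en-2-ynoic acid | CC(C)(C)[Si](C)(C)OCC/C(C)=C\CCC#CC(=O)O
F7 | step 2 | methyl (6Z)-9-[(tert-butyldimethylsilyl)oxy]-7-methylnon-6-en-2-ynoate | CC(C)(C)[Si](C)(C)OCC/C(C)=C\CCC#CC(=O)OC
F8 | step 2 | methyl (2Z,6Z)-9-[(tert-butyldimethylsilyl)oxy]-3,7-dimethylnona-2,6-dienoate | CC(C)(C)[Si](C)(C)OCC/C(C)=C\CC/C(C)=C\C(=O)OC
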